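## Retrosynthetic overview

1. The C15–O ester bond is cut last: allylic alcohol 24 plus 30-silyloxytriacontanoic acid 31, whose C30 chain is a copper-catalysed Grignard union of two C15 units from 15-pentadecanolide.
2. The side chain C12–C16 is grown from a C11 aldehyde (Wittig, hydrogenation, Horner–Wadsworth–Emmons). The C7=C8 alkene is drawn from a C7 ketone through its more substituted enol triflate.
3. Feature used: ring B (C5–C10) holds the trans fusion bond C5–C10, the quaternary C10 with methyl C20, and the C9 branch C11. With oxygen imagined on C7 it is the cyclohexene of a Diels–Alder adduct, so C5–C10 and C8–C9 are cut together.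
4. Key disconnection: intramolecular Diels–Alder reaction of silyloxytrienal 14 (diene C5=C6–C7(OTES)=C8, dienophile C9=C10–C11HO, tether C1–C4). Rings A and B form in the same step, ring B as the cycloaddition ring and ring A as the tether ring; no ring exists before it.
5. Trienal 14 comes from geranyl acetate (C1–C3, C9–C11, C20), an isobutyrate ketene acetal (C4, C5, C18, C19; the enantioselective aldol sets C3) and a ketophosphonate (C6–C8, C17).

Key step: step 10

Remark: atom numbers are those of the labdane skeleton of the target (ring A C1–C5 and C10; ring B C5–C10; side chain C11–C15 with C16 on C13; C17 on C8; C18, C19 on C4; C20 on C10). The acyl chain is read as 30-hydroxytriacontanoate (29 methylene groups), and the target is (3R,5S,9R,10S).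

## Route

Step 1
Reactants: 1 geranyl acetate
Product: 3 (2E)-3-methyl-6-oxohex-2-en-1-yl acetate, via secondary ozonide 2 (not isolated)
Conditions: O3 (1.0 equiv, Sudan Red 7B as end-point indicator), CH2Cl2, −78 °C; then PPh3, −78 °C to rt
Reagents that add atoms: ozone, [O-][O+]=O
Why: Ozone attacks the electron-rich C6=C7 alkene of geranyl acetate much faster than the alkene deactivated by the allylic acetate, so one equivalent followed by PPh3 reduction of the ozonide should give the C3 aldehyde (Criegee ozonolysis with reductive work-up).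

Step 2
Reactants: 3 (2E)-3-methyl-6-oxohex-2-en-1-yl acetate; 4 1-methoxy-2-methyl-1-(trimethylsilyloxy)prop-1-ene
Product: 5 methyl (3R,6E)-8-acetoxy-3-hydroxy-2,2,6-trimethyloct-6-enoate
Conditions: N-tosyl-L-valine (1.1 equiv), BH3·THF (1.0 equiv), CH2Cl2, 0 °C to rt; then 3 and 4 (1.2 equiv), −78 °C; pH 7 buffer work-up
Reagents that add atoms: none
Why: Kiyooka-type enantioselective Mukaiyama aldol addition, in which the oxazaborolidinone from N-tosyl-L-valine and BH3 binds the aldehyde and leaves its Si face open to the ketene acetal, sets C3 as R and builds the quaternary C4 with C18, C19 and C5 in one bond.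

Step 3
Reactants: 5 methyl (3R,6E)-8-acetoxy-3-hydroxy-2,2,6-trimethyloct-6-enoate
Product: 6 methyl (3R,6E)-8-acetoxy-3-[(tert-butyldimethylsilyl)oxy]-2,2,6-trimethyloct-6-enoate
Conditions: TBSOTf, 2,6-lutidine, CH2Cl2, 0 °C
Reagents that add atoms: tert-butyldimethylsilyl triflate (TBSOTf), CC(C)(C)[Si](C)(C)OS(=O)(=O)C(F)(F)F
Why: The hindered secondary hydroxyl beside the quaternary carbon needs the silyl triflate, and lutidine-buffered silyl ether formation leaves ester, acetate and alkene untouched.

Step 4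
Reactants: 6 methyl (3R,6E)-8-acetoxy-3-[(tert-butyldimethylsilyl)oxy]-2,2,6-trimethyloct-6-enoate
Product: 8 (3R,6E)-3-[(tert-butyldimethylsilyl)oxy]-8-hydroxy-2,2,6-trimethyloct-6-enal, via aluminium hemiacetal 7 (not isolated)
Conditions: iBu2AlH (3.3 equiv), CH2Cl2, −78 °C; MeOH at −78 °C, then aqueous potassium sodium tartrate (KNaC4H4O6)
Reagents that add atoms: none
Why: At −78 °C the tetrahedral aluminium hemiacetal of the neopentyl methyl ester should persist until the quench and so stop at the aldehyde, while two further hydride equivalents cleave the acetate to the allylic alkoxide (partial iBu2AlH reduction of an ester).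

Step 5
Reactants: 8 (3R,6E)-3-[(tert-butyldimethylsilyl)oxy]-8-hydroxy-2,2,6-trimethyloct-6-enal; 9 diethyl (2-oxobutyl)phosphonate
Product: 10 (4E,7R,10E)-7-[(tert-butyldimethylsilyl)oxy]-12-hydroxy-6,6,10-trimethyldodeca-4,10-dien-3-one
Conditions: 9 (1.3 equiv), Ba(OH)2 (activated by heating, 0.8 equiv), THF/H2O (40:1), rt
Reagents that add atoms: none
Why: Horner–Wadsworth–Emmons olefination of the non-enolisable α-quaternary aldehyde with the stabilised ketophosphonate under mild Ba(OH)2 conditions tolerates the free hydroxyl and should give the E enone, fixing the E geometry of C5=C6.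

Step 6
Reactants: 10 (4E,7R,10E)-7-[(tert-butyldimethylsilyl)oxy]-12-hydroxy-6,6,10-trimethyldodeca-4,10-dien-3-one
Product: 11 (2E,6R,8E)-6-[(tert-butyldimethylsilyl)oxy]-3,7,7-trimethyl-10-oxododeca-2,8-dien-1-yl acetate
Conditions: Ac2O, pyridine, DMAP (cat.), CH2Cl2, 0 °C to rt
Reagents that add atoms: acetic anhydride, CC(=O)OC(C)=O
Why: Acetylation of the primary allylic alcohol masks the C11 hydroxyl so that the silyl triflate of the next step meets only the ketone.

Step 7
Reactants: 11 (2E,6R,8E)-6-[(tert-butyldimethylsilyl)oxy]-3,7,7-trimethyl-10-oxododeca-2,8-dien-1-yl acetate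
Product: 12 (2E,6R,8E,10Z)-6-[(tert-butyldimethylsilyl)oxy]-3,7,7-trimethyl-10-[(triethylsilyl)oxy]dodeca-2,8,10-trien-1-yl acetate
Conditions: TESOTf (1.2 equiv), Et3N (2.5 equiv), CH2Cl2, −78 to 0 °C; chromatography on Et3N-deactivated silica
Reagents that add atoms: triethylsilyl triflate (TESOTf), CC[Si](CC)(CC)OS(=O)(=O)C(F)(F)F
Why: Soft enolisation with silyl triflate and Et3N silylates only the ethyl ketone, whose sole enolisable position is C8 because C4 is quaternary and the acetate is not enolised here, and ethyl ketones give mainly the Z enol ether (C17 cis to oxygen) that the cycloaddition needs, a minor E isomer being unable to reach the s-cis diene.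

Step 8
Reactants: 12 (2E,6R,8E,10Z)-6-[(tert-butyldimethylsilyl)oxy]-3,7,7-trimethyl-10-[(triethylsilyl)oxy]dodeca-2,8,10-trien-1-yl acetate
Product: 13 (2E,6R,8E,10Z)-6-[(tert-butyldimethylsilyl)oxy]-3,7,7-trimethyl-10-[(triethylsilyl)oxy]dodeca-2,8,10-trien-1-ol
Conditions: iBu2AlH (2.2 equiv), CH2Cl2, −78 °C; aqueous potassium sodium tartrate (KNaC4H4O6)
Reagents that add atoms: none
Why: iBu2AlH cleaves the acetate reductively at −78 °C under aprotic, non-acidic conditions that the enol silyl ether and the TBS ether survive.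

Step 9
Reactants: 13 (2E,6R,8E,10Z)-6-[(tert-butyldimethylsilyl)oxy]-3,7,7-trimethyl-10-[(triethylsilyl)oxy]dodeca-2,8,10-trien-1-ol
Product: 14 (2E,6R,8E,10Z)-6-[(tert-butyldimethylsilyl)oxy]-3,7,7-trimethyl-10-[(triethylsilyl)oxy]dodeca-2,8,10-trienal
Conditions: MnO2 (activated, 20 equiv), CH2Cl2, rt
Reagents that add atoms: none
Why: MnO2 oxidises the primary allylic alcohol to the enal on a neutral surface without touching the enol silyl ether and without E/Z isomerisation of C9=C10 (allylic oxidation).

Step 10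
Reactants: 14 (2E,6R,8E,10Z)-6-[(tert-butyldimethylsilyl)oxy]-3,7,7-trimethyl-10-[(triethylsilyl)oxy]dodeca-2,8,10-trienal
Product: 15 trans-decalin C11 aldehyde (1R,2S,4aS,6R,8aR)-6-[(tert-butyldimethylsilyl)oxy]-2,5,5,8a-tetramethyl-3-[(triethylsilyl)oxy]-1,2,4a,5,6,7,8,8a-octahydronaphthalene-1-carbaldehyde
Conditions: Me2AlCl (1.1 equiv), CH2Cl2 (0.01 M), −78 to −30 °C; pyridine, then aqueous NaHCO3
Reagents that add atoms: none
Why: Me2AlCl bound to the C11 carbonyl lowers the LUMO of the enal, and the s-cis (Z)-2-silyloxydiene C5=C6–C7=C8 adds suprafacially across C9=C10 in a concerted, asynchronous [4+2] cycloaddition, the Lewis-acid-promoted intramolecular Diels–Alder reaction of a terminally activated 1,7,9-decatriene being the closest known reaction type. Ring B (C5 to C10) closes as the cycloaddition ring and ring A closes in the fused mode as the six-membered ring of the four-carbon tether C1–C4, which adopts a chair; the tether leaves no other regiochemistry, so the C7 silyloxy group, although electronically mismatched with the enal β-carbon C10, cannot divert the bond formation. C10 and C9 are set by the E geometry of the enal, which is transferred stereospecifically and puts C11 cis to the C20 methyl, and C8 is set by the Z enol ether together with the endo rule (C17 cis to C11) and is removed later. C5 is set by the endo transition state, aldehyde under the diene and tether anti, which places H5 trans to the C20 methyl and gives the trans ring fusion. The absolute sense is relayed from C3: of the two chair-like endo transition states the one with the C3 silyl ether equatorial should be lower, and this leads to the 3R,5S,8S,9R,10R adduct 15, whose C3, C5, C9 and C10 geometry is that of the target. The step therefore needs endo selectivity, which the Lewis acid on the aldehyde reinforces, and diene-face selectivity, which rests on the equatorial preference of the C3 substituent beside the gem-dimethyl carbon C4 (whose Thorpe–Ingold effect also favours folding), while high dilution and low temperature guard the enol silyl ether against intermolecular Mukaiyama aldol addition.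

Step 11
Reactants: 15 trans-decalin C11 aldehyde; 16 1-(triphenylphosphoranylidene)propan-2-one
Product: 17 (11E)-3-[(tert-butyldimethylsilyl)oxy]-7-[(triethylsilyl)oxy]-14,15-dinorlabda-6,11-dien-13-one
Conditions: 16 (2 equiv), toluene, 100 °C
Reagents that add atoms: none
Why: Wittig olefination with the stabilised acetonyl ylide is neutral, so the enol silyl ether and the equatorial (more stable) C9 configuration are preserved, and it should give the E enone that brings in C12, C13 and C16.

Step 12
Reactants: 17 (11E)-3-[(tert-butyldimethylsilyl)oxy]-7-[(triethylsilyl)oxy]-14,15-dinorlabda-6,11-dien-13-one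
Product: 18 3-[(tert-butyldimethylsilyl)oxy]-7-[(triethylsilyl)oxy]-14,15-dinorlabd-6-en-13-one
Conditions: H2 (1 atm), Pd/C (5 wt % Pd on carbon), EtOAc, Et3N (1 vol %), rt
Reagents that add atoms: none
Why: Catalytic hydrogenation saturates the unhindered disubstituted enone alkene C11=C12 much faster than the hindered trisubstituted enol silyl ether C6=C7, and Et3N suppresses acid-induced loss of the TES group.

Step 13
Reactants: 18 3-[(tert-butyldimethylsilyl)oxy]-7-[(triethylsilyl)oxy]-14,15-dinorlabd-6-en-13-one; 19 triethyl phosphonoacetate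
Product: 20 ethyl (13E)-3-[(tert-butyldimethylsilyl)oxy]-7-[(triethylsilyl)oxy]labda-6,13-dien-15-oate
Conditions: 19, NaH, THF, 0 to 45 °C
Reagents that add atoms: none
Why: Horner–Wadsworth–Emmons olefination of the methyl ketone favours the E trisubstituted enoate (C12 trans to C15), the C7 carbonyl being masked as its enol silyl ether so that only C13 reacts, and any Z isomer should be separable at this stage.

Step 14
Reactants: 20 ethyl (13E)-3-[(tert-butyldimethylsilyl)oxy]-7-[(triethylsilyl)oxy]labda-6,13-dien-15-oate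
Product: 21 ethyl (13E)-3-[(tert-butyldimethylsilyl)oxy]-7-oxolabd-13-en-15-oate with the C8 methyl equatorial
Conditions: K2CO3, EtOH/THF, rt to 40 °C
Reagents that add atoms: none
Why: Carbonate-mediated ethanolysis removes the TES group from the enol ether while the hindered alkyl TBS ether stays, and the basic medium should equilibrate C8 to the equatorial methyl, which relieves the syn-diaxial clash with C20 and places H8 axial for the next step.

Step 15
Reactants: 21 ethyl (13E)-3-[(tert-butyldimethylsilyl)oxy]-7-oxolabd-13-en-15-oate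
Product: 22 ethyl (13E)-3-[(tert-butyldimethylsilyl)oxy]-7-(trifluoromethanesulfonyloxy)labda-7,13-dien-15-oate
Conditions: Tf2O, 2,6-di-tert-butyl-4-methylpyridine, CH2Cl2, 0 °C to rt
Reagents that add atoms: triflic anhydride, O=S(=O)(OS(=O)(=O)C(F)(F)F)C(F)(F)F
Why: Triflic anhydride with a hindered pyridine triflates the ketone oxygen and the resulting cation loses an axial proton toward the more substituted side, so the tetrasubstituted C7=C8 enol triflate (thermodynamic regiochemistry) should predominate.

Step 16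
Reactants: 22 ethyl (13E)-3-[(tert-butyldimethylsilyl)oxy]-7-(trifluoromethanesulfonyloxy)labda-7,13-dien-15-oate
Product: 23 ethyl (13E)-3-[(tert-butyldimethylsilyl)oxy]labda-7,13-dien-15-oate
Conditions: Pd(OAc)2 (5 mol %), PPh3 (10 mol %), HCO2H, Bu3N, DMF, 60 °C
Reagents that add atoms: none
Why: Oxidative addition of zerovalent palladium into the enol triflate, formate-to-hydride exchange and reductive elimination replace OTf by H without moving the C7=C8 alkene (palladium-catalysed formate reduction of an enol triflate), leaving the enoate and the silyl ether intact.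

Step 17
Reactants: 23 ethyl (13E)-3-[(tert-butyldimethylsilyl)oxy]labda-7,13-dien-15-oate
Product: 24 (13E)-3-[(tert-butyldimethylsilyl)oxy]labda-7,13-dien-15-ol
Conditions: iBu2AlH (2.5 equiv), CH2Cl2, −78 °C; aqueous potassium sodium tartrate (KNaC4H4O6)
Reagents that add atoms: none
Why: iBu2AlH reduces the β,β-disubstituted enoate by 1,2-addition to the E allylic alcohol without touching the ring alkene or the silyl ether.

Step 18
Reactants: 25 15-pentadecanolide
Product: 26 15-bromopentadecanoic acid
Conditions: HBr (33 % in AcOH), 80 °C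
Reagents that add atoms: hydrogen bromide, Br
Why: Acid-mediated ring opening of the lactone by bromide at the alkyl oxygen carbon (SN2) is the standard preparation of ω-bromoalkanoic acids from lactones.

Step 19
Reactants: 26 15-bromopentadecanoic acid
Product: 27 15-bromopentadecan-1-ol
Conditions: BH3·THF, THF, 0 °C to rt; aqueous work-up
Reagents that add atoms: none
Why: Borane reduces the carboxylic acid chemoselectively to the primary alcohol and leaves the primary bromide untouched.

Step 20
Reactants: 27 15-bromopentadecan-1-ol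
Product: 28 [(15-bromopentadecyl)oxy](tert-butyl)dimethylsilane
Conditions: TBSCl, imidazole, DMF, rt
Reagents that add atoms: tert-butyldimethylsilyl chloride (TBSCl), CC(C)(C)[Si](C)(C)Cl
Why: Standard silylation of the primary alcohol gives a bromide that can be converted into a Grignard reagent.

Step 21
Reactants: 28 [(15-bromopentadecyl)oxy](tert-butyl)dimethylsilane; 26 15-bromopentadecanoic acid
Product: 31 30-[(tert-butyldimethylsilyl)oxy]triacontanoic acid, via Grignard reagent 29 (not isolated), via magnesium carboxylate 30 (not isolated)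
Conditions: 28, Mg, THF, 40 °C; separately 26, MeMgCl (1.0 equiv), THF, −20 °C; then combine with Li2CuCl4 (3 mol %), THF, −20 °C to rt; aqueous NH4Cl
Reagents that add atoms: none
Why: The Grignard reagent couples with the primary bromide of the pre-formed magnesium carboxylate under Li2CuCl4 catalysis (copper-catalysed sp3–sp3 Grignard–alkyl halide coupling), the carboxylate being inert toward the Grignard reagent at low temperature, which joins the two C15 units into the C30 chain.

Step 22
Reactants: 24 (13E)-3-[(tert-butyldimethylsilyl)oxy]labda-7,13-dien-15-ol; 31 30-[(tert-butyldimethylsilyl)oxy]triacontanoic acid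
Product: 32 (13E)-3-[(tert-butyldimethylsilyl)oxy]labda-7,13-dien-15-yl 30-[(tert-butyldimethylsilyl)oxy]triacontanoate
Conditions: EDC·HCl, DMAP, CH2Cl2/THF, rt
Reagents that add atoms: none
Why: Carbodiimide/DMAP (Steglich) esterification acylates the only free hydroxyl, the primary allylic C15 alcohol, under neutral conditions without allylic transposition.

Step 23
Reactants: 32 (13E)-3-[(tert-butyldimethylsilyl)oxy]labda-7,13-dien-15-yl 30-[(tert-butyldimethylsilyl)oxy]triacontanoate
Product: 33 (13E)-(3R,5S,9R,10S)-3-hydroxylabda-7,13-dien-15-yl 30-hydroxytriacontanoate (CNP0303636.1)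
Conditions: HF·pyridine, pyridine, THF, 0 °C to rt
Reagents that add atoms: none
Why: Buffered HF·pyridine cleaves both silyl ethers (the primary one fast, the hindered C3 one more slowly) without hydrolysing or ionising the allylic ester and without moving the C7=C8 or C13=C14 alkenes.

## Compound list

1 | geranyl acetate | CC(C)=CCC/C(C)=C/COC(C)=O | starting material
2 | secondary ozonide of the C6=C7 alkene, (2E)-5-(5,5-dimethyl-1,2,4-trioxolan-3-yl)-3-methylpent-2-en-1-yl acetate | CC1(C)OOC(CC/C(C)=C/COC(C)=O)O1 | intermediate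
3 | (2E)-3-methyl-6-oxohex-2-en-1-yl acetate | O=CCC/C(C)=C/COC(C)=O | intermediate
4 | 1-methoxy-2-methyl-1-(trimethylsilyloxy)prop-1-ene (methyl trimethylsilyl dimethylketene acetal) | COC(O[Si](C)(C)C)=C(C)C | starting material
5 | methyl (3R,6E)-8-acetoxy-3-hydroxy-2,2,6-trimethyloct-6-enoate | COC(=O)C(C)(C)[C@H](O)CC/C(C)=C/COC(C)=O | intermediate
6 | methyl (3R,6E)-8-acetoxy-3-[(tert-butyldimethylsilyl)oxy]-2,2,6-trimethyloct-6-enoate | COC(=O)C(C)(C)[C@H](O[Si](C)(C)C(C)(C)C)CC/C(C)=C/COC(C)=O | intermediate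
7 | diisobutylaluminium hemiacetal at C1 and diisobutylaluminium alkoxide at C8 of the reduced ester 6 | COC(O[Al](CC(C)C)CC(C)C)C(C)(C)[C@H](O[Si](C)(C)C(C)(C)C)CC/C(C)=C/CO[Al](CC(C)C)CC(C)C | intermediate
8 | (3R,6E)-3-[(tert-butyldimethylsilyl)oxy]-8-hydroxy-2,2,6-trimethyloct-6-enal | O=CC(C)(C)[C@H](O[Si](C)(C)C(C)(C)C)CC/C(C)=C/CO | intermediate
9 | diethyl (2-oxobutyl)phosphonate | CCC(=O)CP(=O)(OCC)OCC | starting material
10 | (4E,7R,10E)-7-[(tert-butyldimethylsilyl)oxy]-12-hydroxy-6,6,10-trimethyldodeca-4,10-dien-3-one | CCC(=O)/C=C/C(C)(C)[C@H](O[Si](C)(C)C(C)(C)C)CC/C(C)=C/CO | intermediate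
11 | (2E,6R,8E)-6-[(tert-butyldimethylsilyl)oxy]-3,7,7-trimethyl-10-oxododeca-2,8-dien-1-yl acetate | CCC(=O)/C=C/C(C)(C)[C@H](O[Si](C)(C)C(C)(C)C)CC/C(C)=C/COC(C)=O | intermediate
12 | (2E,6R,8E,10Z)-6-[(tert-butyldimethylsilyl)oxy]-3,7,7-trimethyl-10-[(triethylsilyl)oxy]dodeca-2,8,10-trien-1-yl acetate | C/C=C(O[Si](CC)(CC)CC)/C=C/C(C)(C)[C@H](O[Si](C)(C)C(C)(C)C)CC/C(C)=C/COC(C)=O | intermediate
13 | (2E,6R,8E,10Z)-6-[(tert-butyldimethylsilyl)oxy]-3,7,7-trimethyl-10-[(triethylsilyl)oxy]dodeca-2,8,10-trien-1-ol | C/C=C(O[Si](CC)(CC)CC)/C=C/C(C)(C)[C@H](O[Si](C)(C)C(C)(C)C)CC/C(C)=C/CO | intermediate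
14 | (2E,6R,8E,10Z)-6-[(tert-butyldimethylsilyl)oxy]-3,7,7-trimethyl-10-[(triethylsilyl)oxy]dodeca-2,8,10-trienal (silyloxytrienal, key-step precursor) | C/C=C(O[Si](CC)(CC)CC)/C=C/C(C)(C)[C@H](O[Si](C)(C)C(C)(C)C)CC/C(C)=C/C=O | intermediate
15 | (1R,2S,4aS,6R,8aR)-6-[(tert-butyldimethylsilyl)oxy]-2,5,5,8a-tetramethyl-3-[(triethylsilyl)oxy]-1,2,4a,5,6,7,8,8a-octahydronaphthalene-1-carbaldehyde (labdane locants: 3-OTBS equatorial, 7-OTES, C6=C7, trans fusion, C17, C11 and C20 mutually cis; 3R,5S,8S,9R,10R) | C[C@@H]1C(O[Si](CC)(CC)CC)=C[C@@H]2C(C)(C)[C@H](O[Si](C)(C)C(C)(C)C)CC[C@@]2(C)[C@@H]1C=O | intermediate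
16 | 1-(triphenylphosphoranylidene)propan-2-one | CC(=O)C=P(c1ccccc1)(c1ccccc1)c1ccccc1 | starting material
17 | (11E)-3-[(tert-butyldimethylsilyl)oxy]-7-[(triethylsilyl)oxy]-14,15-dinorlabda-6,11-dien-13-one (ring configuration as in 15) | C[C@@H]1C(O[Si](CC)(CC)CC)=C[C@@H]2C(C)(C)[C@H](O[Si](C)(C)C(C)(C)C)CC[C@@]2(C)[C@@H]1/C=C/C(C)=O | intermediate
18 | 3-[(tert-butyldimethylsilyl)oxy]-7-[(triethylsilyl)oxy]-14,15-dinorlabd-6-en-13-one (ring configuration as in 15) | C[C@@H]1C(O[Si](CC)(CC)CC)=C[C@@H]2C(C)(C)[C@H](O[Si](C)(C)C(C)(C)C)CC[C@@]2(C)[C@@H]1CCC(C)=O | intermediate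
19 | triethyl phosphonoacetate | CCOC(=O)CP(=O)(OCC)OCC | starting material
20 | ethyl (13E)-3-[(tert-butyldimethylsilyl)oxy]-7-[(triethylsilyl)oxy]labda-6,13-dien-15-oate (ring configuration as in 15) | C[C@@H]1C(O[Si](CC)(CC)CC)=C[C@@H]2C(C)(C)[C@H](O[Si](C)(C)C(C)(C)C)CC[C@@]2(C)[C@@H]1CC/C(C)=C/C(=O)OCC | intermediate
21 | ethyl (13E)-3-[(tert-butyldimethylsilyl)oxy]-7-oxolabd-13-en-15-oate (C17 equatorial, trans to the C9 chain; C3, C5, C9, C10 as in 15) | C[C@H]1C(=O)C[C@@H]2C(C)(C)[C@H](O[Si](C)(C)C(C)(C)C)CC[C@@]2(C)[C@@H]1CC/C(C)=C/C(=O)OCC | intermediate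
22 | ethyl (13E)-3-[(tert-butyldimethylsilyl)oxy]-7-(trifluoromethanesulfonyloxy)labda-7,13-dien-15-oate | CC1=C(OS(=O)(=O)C(F)(F)F)C[C@@H]2C(C)(C)[C@H](O[Si](C)(C)C(C)(C)C)CC[C@@]2(C)[C@@H]1CC/C(C)=C/C(=O)OCC | intermediate
23 | ethyl (13E)-3-[(tert-butyldimethylsilyl)oxy]labda-7,13-dien-15-oate | CC1=CC[C@@H]2C(C)(C)[C@H](O[Si](C)(C)C(C)(C)C)CC[C@@]2(C)[C@@H]1CC/C(C)=C/C(=O)OCC | intermediate
24 | (13E)-3-[(tert-butyldimethylsilyl)oxy]labda-7,13-dien-15-ol | CC1=CC[C@@H]2C(C)(C)[C@H](O[Si](C)(C)C(C)(C)C)CC[C@@]2(C)[C@@H]1CC/C(C)=C/CO | intermediate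
25 | 15-pentadecanolide | O=C1CCCCCCCCCCCCCCO1 | starting material
26 | 15-bromopentadecanoic acid | OC(=O)CCCCCCCCCCCCCCBr | intermediate
27 | 15-bromopentadecan-1-ol | OCCCCCCCCCCCCCCCBr | intermediate
28 | [(15-bromopentadecyl)oxy](tert-butyl)dimethylsilane | CC(C)(C)[Si](C)(C)OCCCCCCCCCCCCCCCBr | intermediate
29 | {15-[(tert-butyldimethylsilyl)oxy]pentadecyl}magnesium bromide | CC(C)(C)[Si](C)(C)OCCCCCCCCCCCCCCC[Mg]Br | intermediate
30 | chloromagnesium 15-bromopentadecanoate | Cl[Mg]OC(=O)CCCCCCCCCCCCCCBr | intermediate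
31 | 30-[(tert-butyldimethylsilyl)oxy]triacontanoic acid | OC(=O)CCCCCCCCCCCCCCCCCCCCCCCCCCCCCO[Si](C)(C)C(C)(C)C | intermediate
32 | (13E)-3-[(tert-butyldimethylsilyl)oxy]labda-7,13-dien-15-yl 30-[(tert-butyldimethylsilyl)oxy]triacontanoate | CC1=CC[C@@H]2C(C)(C)[C@H](O[Si](C)(C)C(C)(C)C)CC[C@@]2(C)[C@@H]1CC/C(C)=C/COC(=O)CCCCCCCCCCCCCCCCCCCCCCCCCCCCCO[Si](C)(C)C(C)(C)C | intermediate
33 | (13E)-(3R,5S,9R,10S)-3-hydroxylabda-7,13-dien-15-yl 30-hydroxytriacontanoate (CNP0303636.1) | CC1=CC[C@@H]2C(C)(C)[C@H](O)CC[C@@]2(C)[C@@H]1CC/C(C)=C/COC(=O)CCCCCCCCCCCCCCCCCCCCCCCCCCCCCO | target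

## Step count and risks

Total: 23 steps. Longest linear sequence: 19 steps (steps 1–17, 22 and 23, from geranyl acetate). The C30 acid branch takes 4 steps (18–21).

Steps most likely to fail:

1. Step 10 (cycloaddition). The single C3 stereocentre may discriminate poorly between the two chair-like endo transition states (poor diene-face selectivity). The endo preference may erode with the trisubstituted dienophile. The Lewis acid may desilylate the enol ether or start intermolecular Mukaiyama addition before ring closure. Fallback (auxiliary-controlled cycloaddition of a trienoyl imide), from hydroxy enone 10 back to adduct 15: MnO2 oxidises 10 to the keto enal F1, and NaClO2/NaH2PO4/2-methyl-2-butene (Pinnick oxidation) gives the keto acid F2. Pivaloyl chloride/Et3N forms the mixed anhydride F3 (not isolated), which acylates (4R)-4-benzyl-1,3-oxazolidin-2-one in the presence of LiCl to give the imide F4. TESOTf/Et3N at −78 °C gives the silyloxytriene imide F5. Me2AlCl (1.4 equiv, CH2Cl2, −30 °C) chelates the two imide carbonyls, and the benzyl group should shield the unwanted face of C9 in the s-cis enoyl unit, in the same sense as the C3-directed chair, to give the endo imide adduct F6. LiBH4/MeOH removes the auxiliary to give the C11 alcohol F7, and Dess–Martin periodinane with pyridine returns 15.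

2. Step 15 (enol triflate regiochemistry). Proton loss from C6 instead of C8 would give the C6=C7 enol triflate, and the hindered ketone may react sluggishly. Fallback (reduction and elimination instead of enol triflate reduction), from ketone 21 to dienoate 23: Li[sBu3BH] in THF at −78 °C attacks from the equatorial side to give the axial C7 alcohol F8. POCl3 in pyridine converts it into the dichlorophosphate F9 (not isolated), which should lose the anti-periplanar axial H8 in an E2 elimination with Zaitsev orientation to give the trisubstituted C7=C8 alkene 23.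

3. Step 4 (partial reduction). The hydride is shared between two ester groups, so over-reduction of the C5 ester to the alcohol or incomplete acetate cleavage may blur the aldehyde oxidation level. Fallback (full reduction and re-differentiation), from ester 6 to enone acetate 11: LiAlH4 in THF reduces both esters to the diol F10. AcCl/2,4,6-collidine at −78 °C should acetylate only the unhindered allylic hydroxyl, the neopentyl one reacting slowly, to give the monoacetate F11. Dess–Martin periodinane gives the aldehyde F12, and Horner–Wadsworth–Emmons reaction with 9 (LiCl, iPr2NEt, MeCN) gives 11 directly, which makes steps 5 and 6 unnecessary.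

Further compounds
F1 | step 10 | (2E,6R,8E)-6-[(tert-butyldimethylsilyl)oxy]-3,7,7-trimethyl-10-oxododeca-2,8-dienal | CCC(=O)/C=C/C(C)(C)[C@H](O[Si](C)(C)C(C)(C)C)CC/C(C)=C/C=O
F2 | step 10 | (2E,6R,8E)-6-[(tert-butyldimethylsilyl)oxy]-3,7,7-trimethyl-10-oxododeca-2,8-dienoic acid | CCC(=O)/C=C/C(C)(C)[C@H](O[Si](C)(C)C(C)(C)C)CC/C(C)=C/C(=O)O
F3 | step 10 | mixed anhydride of F2 with pivalic acid | CCC(=O)/C=C/C(C)(C)[C@H](O[Si](C)(C)C(C)(C)C)CC/C(C)=C/C(=O)OC(=O)C(C)(C)C
F4 | step 10 | (4R)-4-benzyl-3-[(2E,6R,8E)-6-[(tert-butyldimethylsilyl)oxy]-3,7,7-trimethyl-10-oxododeca-2,8-dienoyl]-1,3-oxazolidin-2-one | CCC(=O)/C=C/C(C)(C)[C@H](O[Si](C)(C)C(C)(C)C)CC/C(C)=C/C(=O)N1[C@H](Cc2ccccc2)COC1=O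
F5 | step 10 | (4R)-4-benzyl-3-[(2E,6R,8E,10Z)-6-[(tert-butyldimethylsilyl)oxy]-3,7,7-trimethyl-10-[(triethylsilyl)oxy]dodeca-2,8,10-trienoyl]-1,3-oxazolidin-2-one | C/C=C(O[Si](CC)(CC)CC)/C=C/C(C)(C)[C@H](O[Si](C)(C)C(C)(C)C)CC/C(C)=C/C(=O)N1[C@H](Cc2ccccc2)COC1=O
F6 | step 10 | imide analogue of adduct 15 (C11 as N-acyl (4R)-4-benzyl-1,3-oxazolidin-2-one, ring configuration as in 15) | C[C@@H]1C(O[Si](CC)(CC)CC)=C[C@@H]2C(C)(C)[C@H](O[Si](C)(C)C(C)(C)C)CC[C@@]2(C)[C@@H]1C(=O)N3[C@H](Cc4ccccc4)COC3=O
F7 | step 10 | C11 primary alcohol corresponding to adduct 15 | C[C@@H]1C(O[Si](CC)(CC)CC)=C[C@@H]2C(C)(C)[C@H](O[Si](C)(C)C(C)(C)C)CC[C@@]2(C)[C@@H]1CO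
F8 | step 15 | ethyl (13E)-3-[(tert-butyldimethylsilyl)oxy]-7-hydroxylabd-13-en-15-oate with axial 7-OH and equatorial C17 | C[C@H]1[C@@H](O)C[C@@H]2C(C)(C)[C@H](O[Si](C)(C)C(C)(C)C)CC[C@@]2(C)[C@@H]1CC/C(C)=C/C(=O)OCC
F9 | step 15 | C7 dichlorophosphate of F8 | C[C@H]1[C@@H](OP(=O)(Cl)Cl)C[C@@H]2C(C)(C)[C@H](O[Si](C)(C)C(C)(C)C)CC[C@@]2(C)[C@@H]1CC/C(C)=C/C(=O)OCC
F10 | step 4 | (3R,6E)-3-[(tert-butyldimethylsilyl)oxy]-2,2,6-trimethyloct-6-ene-1,8-diol | OCC(C)(C)[C@H](O[Si](C)(C)C(C)(C)C)CC/C(C)=C/CO
F11 | step 4 | (2E,6R)-6-[(tert-butyldimethylsilyl)oxy]-8-hydroxy-3,7,7-trimethyloct-2-en-1-yl acetate | OCC(C)(C)[C@H](O[Si](C)(C)C(C)(C)C)CC/C(C)=C/COC(C)=O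
F12 | step 4 | (2E,6R)-6-[(tert-butyldimethylsilyl)oxy]-3,7,7-trimethyl-8-oxooct-2-en-1-yl acetate | O=CC(C)(C)[C@H](O[Si](C)(C)C(C)(C)C)CC/C(C)=C/COC(C)=O
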